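**Retrosynthetic overview**
- Target ⇒ achiral 3-O-(4-O-methylgalloyl)cyanidin salt. C2 and C3 are both set in one reductase-like H−/H+/H− reduction of the anthocyanidin. The ester is carried from the first step, not made last.
- Anthocyanidin salt ⇒ open-chain chalcone. Ring C closes by attack of the ring A phenol oxygen on C2 (O1–C2) and loss of water, which is the plant's chalcone → flavonoid → anthocyanidin logic run in one flask.
- Chalcone ⇒ C3–C4 aldol condensation of 2,4,6-trihydroxybenzaldehyde (ring A) with a phenacyl ester (ring B plus galloyl ring D).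
- Phenacyl ester ⇒ carboxylate of 4-O-methylgallic acid + 4-(chloroacetyl)catechol.
- Ring order: rings A, B and D are bought. Ring C is the only ring formed (step 2) and is then reduced (step 3). No protecting groups are used.

Assumption: the SMILES is read as the (2R,3R), 2,3-cis series of natural (−)-epicatechin, and the three starting materials are taken as catalogue chemicals.

**Step 1**
Reactants: 1 3,5-dihydroxy-4-methoxybenzoic acid (4-O-methylgallic acid); 2 2-chloro-1-(3,4-dihydroxyphenyl)ethan-1-one
Product: 3 2-(3,4-dihydroxyphenyl)-2-oxoethyl 3,5-dihydroxy-4-methoxybenzoate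
Conditions: KHCO3 (1.0 equiv), NaI (10 mol %), DMF, 40 °C, argon
Reagents that add atoms: none
Why: SN2 O-alkylation of a carboxylate by an α-haloketone (phenacyl ester formation with Finkelstein catalysis); one equivalent of hydrogencarbonate deprotonates only the CO2H (pKa about 4 against 7.5–10 for the phenols), so the phenols stay neutral and unreactive, and no stereocentre is formed.

**Step 2**
Reactants: 3 2-(3,4-dihydroxyphenyl)-2-oxoethyl 3,5-dihydroxy-4-methoxybenzoate; 4 2,4,6-trihydroxybenzaldehyde
Product: 7 3-O-(4-O-methylgalloyl)cyanidin triflate [2-(3,4-dihydroxyphenyl)-5,7-dihydroxy-3-(3,5-dihydroxy-4-methoxybenzoyloxy)chromenylium trifluoromethanesulfonate], via chalcone 5 (not isolated), via hemiketal 6 (not isolated)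
Conditions: TfOH (3 equiv), dry EtOAc, 0 °C to rt, 48 h, argon; Et2O, filter under argon
Reagents that add atoms: trifluoromethanesulfonic acid, O=S(=O)(O)C(F)(F)F
Why: Robinson-type acid-catalysed aldol condensation and cyclodehydration: the enol of 3 adds to protonated 4 and loses water to chalcone 5, whose ring A hydroxyl adds to the C2 carbonyl (O1–C2 closure of ring C) to give hemiketal 6, and loss of a second water gives the aromatic flavylium ion as thermodynamic sink; the medium is non-nucleophilic so the 3-ester stays, and the product is achiral.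

**Step 3**
Reactants: 7 3-O-(4-O-methylgalloyl)cyanidin triflate
Product: 10 (2R,3R)-epicatechin 3-O-(4-O-methylgallate), via flav-2-ene ester 8 (not isolated), via flavan-2-ylium ion 9 (not isolated)
Conditions: Hantzsch ester (1.00 equiv), THF–CF3CH2OH 1:1, 0 °C, argon; then Ru(OTf)(TsDPEN)(p-cymene) (2 mol %, as the single enantiomer that leads to the (2R,3R) product), H2 (50 bar), 25 °C
Reagents that add atoms: none
Why: Proposed new method: a chemical copy of anthocyanidin reductase (two hydrides with a protonation in between, here H− at C4, H+ at C3, H− at C2). The NADPH model Hantzsch ester gives its hydride to the unhindered C4 of the flavylium ion (known 1,4-reduction of benzopyrylium ions), which clears the flask of electrophilic 7 before any nucleophilic flavan is present and leaves a pyridinium triflate buffer. The cationic divalent ruthenium complex then splits H2 into Ru–H and TfOH, and the acid protonates enol ether 8 reversibly at C3 to the oxocarbenium ion 9, stabilised by the 4'-hydroxyaryl group and racemising through 8, so the reduction is a dynamic kinetic resolution. Ru–H attacks C2 of the matched (3R)-ion on the face anti to the pseudo-axial, carbonyl-bridging 3-acyloxy group, which forces 2,3-cis and fixes C2 and C3 together as (2R,3R). The ester also blocks the flavan-3-one tautomer that a free 3-OH would open. The closest known reactions are the outer-sphere ionic asymmetric hydrogenation of 2,3-disubstituted quinolines to cis-tetrahydroquinolines and of isochromenylium ions with the same Ru(OTf)(TsDPEN)(arene) family, and the racemic hydrogenation of cyanidin chloride to (±)-epicatechin. The sense of induction is not assigned in advance but is read from the first run by chiral HPLC, and both enantiomers of the complex are sold.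

**Compound list**
1 | 3,5-dihydroxy-4-methoxybenzoic acid (4-O-methylgallic acid) | COc1c(O)cc(C(=O)O)cc1O | starting material
2 | 2-chloro-1-(3,4-dihydroxyphenyl)ethan-1-one | O=C(CCl)c1ccc(O)c(O)c1 | starting material
3 | 2-(3,4-dihydroxyphenyl)-2-oxoethyl 3,5-dihydroxy-4-methoxybenzoate | COc1c(O)cc(C(=O)OCC(=O)c2ccc(O)c(O)c2)cc1O | intermediate
4 | 2,4,6-trihydroxybenzaldehyde | O=Cc1c(O)cc(O)cc1O | starting material
5 | (E)-1-(3,4-dihydroxyphenyl)-1-oxo-3-(2,4,6-trihydroxyphenyl)prop-2-en-2-yl 3,5-dihydroxy-4-methoxybenzoate (chalcone, ring A cis to the aroyl group) | COc1c(O)cc(C(=O)O/C(=C/c2c(O)cc(O)cc2O)C(=O)c2ccc(O)c(O)c2)cc1O | intermediate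
6 | 2-(3,4-dihydroxyphenyl)-2,5,7-trihydroxy-2H-chromen-3-yl 3,5-dihydroxy-4-methoxybenzoate (racemic hemiketal) | COc1c(O)cc(C(=O)OC2=Cc3c(O)cc(O)cc3OC2(O)c2ccc(O)c(O)c2)cc1O | intermediate
7 | 2-(3,4-dihydroxyphenyl)-5,7-dihydroxy-3-(3,5-dihydroxy-4-methoxybenzoyloxy)chromenylium trifluoromethanesulfonate | COc1c(O)cc(C(=O)Oc2cc3c(O)cc(O)cc3[o+]c2-c2ccc(O)c(O)c2)cc1O.[O-]S(=O)(=O)C(F)(F)F | intermediate
8 | 2-(3,4-dihydroxyphenyl)-5,7-dihydroxy-4H-chromen-3-yl 3,5-dihydroxy-4-methoxybenzoate (flav-2-ene ester) | COc1c(O)cc(C(=O)OC2=C(c3ccc(O)c(O)c3)Oc3cc(O)cc(O)c3C2)cc1O | intermediate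
9 | (3R)-2-(3,4-dihydroxyphenyl)-5,7-dihydroxy-3-(3,5-dihydroxy-4-methoxybenzoyloxy)-3,4-dihydrochromenylium trifluoromethanesulfonate (the enantiomer that reacts on) | COc1c(O)cc(C(=O)O[C@@H]2Cc3c(O)cc(O)cc3[O+]=C2c2ccc(O)c(O)c2)cc1O.[O-]S(=O)(=O)C(F)(F)F | intermediate
10 | (2R,3R)-2-(3,4-dihydroxyphenyl)-5,7-dihydroxychroman-3-yl 3,5-dihydroxy-4-methoxybenzoate, epicatechin 3-O-(4-O-methylgallate) | COc1c(O)cc(C(=O)O[C@@H]2Cc3c(O)cc(O)cc3O[C@@H]2c2ccc(O)c(O)c2)cc1O | target

**Total step count:** 3. **Longest linear sequence:** 3.

**Steps most likely to fail**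

Step 3 carries the highest risk. The ionic asymmetric hydrogenation is untested on a polyphenolic flavylium ester. Possible failures are low ee, some 2,3-trans product, or binding of the catechols to ruthenium.
The fallback sets out from 7 and comes back at 10. It gives up catalytic induction and uses the classical syn-hydrogenation that turns cyanidin salts into racemic epicatechin.
- Compound 7 is hydrogenated over PtO2 (H2 1 bar, EtOH–AcOH, rt) to the racemic 2,3-cis ester.
- That product is 10 together with its mirror image, (2S,3S)-ent-epicatechin 3-O-(4-O-methylgallate) F1.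
- The two are separated by preparative HPLC on an amylose tris(3,5-dimethylphenylcarbamate) phase.

Step 2 is the second risk. Electron-rich aldehyde 4 may self-condense, and the activated 3-ester may be lost to the water that the condensation releases.
The fallback sets out from 3 and comes back at 8. It replaces the aldol C3–C4 disconnection by a Friedel–Crafts C4–C4a bond at the lower oxidation level, so neither aldehyde 4 nor a flavylium ester is ever present.
- Compound 3 is α-methylenated with (CH2O)n and i-Pr2NH·CF3CO2H in THF at reflux. This gives the captodative enone 3-(3,4-dihydroxyphenyl)-3-oxoprop-1-en-2-yl 3,5-dihydroxy-4-methoxybenzoate F2.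
- Phloroglucinol (3 equiv) adds through carbon to F2 with TfOH (10 mol %) in MeCN at rt. The product is the racemic dihydrochalcone 1-(3,4-dihydroxyphenyl)-1-oxo-3-(2,4,6-trihydroxyphenyl)propan-2-yl 3,5-dihydroxy-4-methoxybenzoate F3.
- F3 closes O1–C2 to the hemiketal 2-(3,4-dihydroxyphenyl)-2,5,7-trihydroxychroman-3-yl 3,5-dihydroxy-4-methoxybenzoate F4.
- Over 4 Å molecular sieves F4 loses water to 8.
- Compound 8 enters the hydrogenation half of step 3 without Hantzsch ester.

Step 1 is the third risk. Phenoxide alkylation may compete, and the catechol may oxidise in air under base.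
The fallback sets out from 2 (with 1 as partner) and comes back at 3. It turns the activation round, so the alcohol is activated under neutral conditions and no base is present.
- Compound 2 is heated with HCO2Na in aqueous EtOH. This gives 2-(3,4-dihydroxyphenyl)-2-oxoethyl formate F5.
- F5 hydrolyses in the same pot to 2-hydroxy-1-(3,4-dihydroxyphenyl)ethan-1-one F6.
- F6 and 1 are joined by a chemoselective Mitsunobu esterification (PPh3, DIAD, THF, 0 °C to rt). Only the primary alcohol is activated and only the carboxylic acid is acidic enough to act as the nucleophile, which gives 3.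

**Further compounds**
F1 | step 3 | (2S,3S)-2-(3,4-dihydroxyphenyl)-5,7-dihydroxychroman-3-yl 3,5-dihydroxy-4-methoxybenzoate (mirror image of 10) | COc1c(O)cc(C(=O)O[C@H]2Cc3c(O)cc(O)cc3O[C@H]2c2ccc(O)c(O)c2)cc1O
F2 | step 2 | 3-(3,4-dihydroxyphenyl)-3-oxoprop-1-en-2-yl 3,5-dihydroxy-4-methoxybenzoate | C=C(OC(=O)c1cc(O)c(OC)c(O)c1)C(=O)c1ccc(O)c(O)c1
F3 | step 2 | 1-(3,4-dihydroxyphenyl)-1-oxo-3-(2,4,6-trihydroxyphenyl)propan-2-yl 3,5-dihydroxy-4-methoxybenzoate (racemic) | COc1c(O)cc(C(=O)OC(Cc2c(O)cc(O)cc2O)C(=O)c2ccc(O)c(O)c2)cc1O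
F4 | step 2 | 2-(3,4-dihydroxyphenyl)-2,5,7-trihydroxychroman-3-yl 3,5-dihydroxy-4-methoxybenzoate (racemic hemiketal, diastereomer mixture) | COc1c(O)cc(C(=O)OC2Cc3c(O)cc(O)cc3OC2(O)c2ccc(O)c(O)c2)cc1O
F5 | step 1 | 2-(3,4-dihydroxyphenyl)-2-oxoethyl formate | O=COCC(=O)c1ccc(O)c(O)c1
F6 | step 1 | 2-hydroxy-1-(3,4-dihydroxyphenyl)ethan-1-one | OCC(=O)c1ccc(O)c(O)c1
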